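**Retrosynthetic overview**

1. Target 33 ⇒ desilylation of 32. The C15–C16 bond and both side-chain stereocentres come from a catalytic asymmetric vinylogous Mukaiyama aldol of E-enal 28 with silyloxyfuran 30, which brings in the butenolide ring preformed.
2. Enal 28 ⇒ Negishi carboalumination/hydroxymethylation of alkyne 25 ⇒ acetylide displacement on C12 iodide 24 ⇒ tetraol 21 ⇒ reduction of lactone 20.
3. Lactone 20 ⇒ acid-mediated lactonisation of the Δ8(9) homodrimenic acid 19, which forms the C8–O bond and sets C8 and C9. The γ-lactone O–C8–C9–C11–C12 is the only ring formed in the route and is opened again.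
4. Acid 19 ⇒ excision of aromatic ring C of a 12-methoxypodocarpatriene (Birch reduction, enol ether ozonolysis, decarbonylation), then acetylation and O-methyl cleavage of the ester. The 6α-OH comes from 6-ene formation and hydroboration, the C12 oxygen from Friedel–Crafts acetylation/Baeyer–Villiger, and the isopropyl group is removed by transalkylation.
5. Feature used: rings A and B with C4 (equatorial C18 carboxyl, later CH2OH), C5-H and C10-CH3 are those of dehydroabietic acid 1, and its ring C supplies C8, C9, C11, C12 and C14 (the future C8 methyl).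

Key step: step 15

Remark: abietane/labdane numbering is used (C18 = 4α carbon substituent; side chain C11–C19, C16 = butenolide CH–O, C17 carries the ring methyl); the Re-face preference of Ti(OiPr)4/(R)-BINOL in step 24 is assumed by analogy with other BINOL–titanium carbonyl additions, and (S)-BINOL would be taken if the sense proved opposite.

**Route**

Step 1
Reactants: 1 dehydroabietic acid
Product: 2 methyl dehydroabietate
Conditions: MeI, K2CO3, DMF, rt
Reagents that add atoms: iodomethane, CI
Why: Carboxylate O-alkylation (SN2) masks the hindered C18 acid as a methyl ester that tolerates the Lewis-acid steps that follow.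

Step 2
Reactants: 2 methyl dehydroabietate; 3 acetyl chloride
Product: 4 methyl 12-acetylabieta-8,11,13-trien-18-oate
Conditions: AlCl3 (2.5 equiv), CH2Cl2, 0 °C → rt
Reagents that add atoms: none
Why: Friedel–Crafts acylation should go to C12, the only unhindered position of ring C (C13 is substituted, C11 and C14 are flanked by ring B and the isopropyl group), as is usual for dehydroabietates.

Step 3
Reactants: 4 methyl 12-acetylabieta-8,11,13-trien-18-oate
Product: 5 methyl 12-acetoxyabieta-8,11,13-trien-18-oate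
Conditions: mCPBA, TFA (cat.), CH2Cl2, 0 °C → rt
Reagents that add atoms: mCPBA, OOC(=O)c1cccc(Cl)c1
Why: Baeyer–Villiger oxidation of the aryl methyl ketone with migration of the electron-rich aryl group creates the C12–O bond.

Step 4
Reactants: 5 methyl 12-acetoxyabieta-8,11,13-trien-18-oate
Product: 6 methyl 12-hydroxyabieta-8,11,13-trien-18-oate
Conditions: K2CO3 (cat.), MeOH, rt
Reagents that add atoms: none
Why: Base-catalysed transesterification cleaves the aryl acetate far faster than the hindered C18 ester and frees the phenol, so that no Fries rearrangement can occur in the next step.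

Step 5
Reactants: 6 methyl 12-hydroxyabieta-8,11,13-trien-18-oate
Product: 7 methyl 12-hydroxypodocarpa-8,11,13-trien-18-oate
Conditions: AlCl3 (4 equiv), toluene, rt → 50 °C
Reagents that add atoms: none
Why: Retro-Friedel–Crafts dealkylation (transalkylation to toluene): the aluminium phenoxide directs ipso-protonation to C13, ortho to oxygen, the isopropyl cation is passed to the solvent, and C9 (meta to oxygen) is not protonated, so the C9–C10 bond and the trans ring fusion should stay intact.

Step 6
Reactants: 7 methyl 12-hydroxypodocarpa-8,11,13-trien-18-oate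
Product: 8 methyl 12-methoxypodocarpa-8,11,13-trien-18-oate
Conditions: MeI, K2CO3, acetone, reflux
Reagents that add atoms: iodomethane, CI
Why: Williamson O-methylation gives the anisole that activates C7 and later directs the Birch reduction.

Step 7
Reactants: 8 methyl 12-methoxypodocarpa-8,11,13-trien-18-oate
Product: 9 methyl 12-methoxypodocarpa-6,8,11,13-tetraen-18-oate
Conditions: DDQ (1.3 equiv), dry 1,4-dioxane, reflux
Reagents that add atoms: none
Why: DDQ dehydrogenation: hydride abstraction from C7 (benzylic, para to the C12 methoxy group) and loss of H6 should give the styrene-type 6-ene without touching C5 or C10.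

Step 8
Reactants: 9 methyl 12-methoxypodocarpa-6,8,11,13-tetraen-18-oate
Product: 10 12-methoxypodocarpa-6,8,11,13-tetraen-18-ol
Conditions: LiAlH4, THF, 0 °C → reflux
Reagents that add atoms: none
Why: Hydride reduction of the neopentyl ester gives the C18 primary alcohol; the styrene is inert to LiAlH4.

Step 9
Reactants: 10 12-methoxypodocarpa-6,8,11,13-tetraen-18-ol
Product: 12 12-methoxypodocarpa-8,11,13-triene-6α,18-diol, via cyclic 6α-alkylborinate 11 (not isolated)
Conditions: BH3·THF (3 equiv), THF, 0 °C → rt; then 3 M NaOH, 30% H2O2, 0 °C → rt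
Reagents that add atoms: borane–THF, [BH3-][O+]1CCCC1 (boron of 11); hydrogen peroxide, OO (oxygen of the 6α-OH)
Why: Brown hydroboration–oxidation: boron adds to C6 (anti-Markovnikov for a p-methoxystyrene, reinforced by delivery from the C18 alkoxyborane on the α face) because the β face is blocked by the axial C10 and C4 methyl groups, and oxidation with retention gives the equatorial 6α-alcohol.

Step 10
Reactants: 12 12-methoxypodocarpa-8,11,13-triene-6α,18-diol
Product: 13 12-methoxypodocarpa-8(9),12-diene-6α,18-diol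
Conditions: Li (excess), NH3(l)/THF/t-BuOH, −78 → −33 °C; NH4Cl
Reagents that add atoms: none
Why: Birch reduction of the anisole protonates the unsubstituted C11 and C14, leaving the tetrasubstituted C8=C9 alkene and the C12=C13 methyl enol ether, with the two alkoxides as spectators.

Step 11
Reactants: 13 12-methoxypodocarpa-8(9),12-diene-6α,18-diol
Product: 15 methyl 6α,18-dihydroxy-13-oxo-12,13-secopodocarp-8(9)-en-12-oate, via 13-methoxy 13-hydroperoxide 14 (not isolated)
Conditions: O3 (1 equiv, Sudan Red 7B end point), CH2Cl2/MeOH, pyridine (cat.), −78 °C; then Me2S, −78 °C → rt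
Reagents that add atoms: ozone, [O-][O+]=O; methanol, CO (methoxy group of 14)
Why: Ozonolysis should select the electron-rich, unhindered enol ether over the hindered tetrasubstituted C8=C9 alkene, cleaving C12=C13 to the C12 methyl ester and, after reduction of the methoxy hydroperoxide, the C13 aldehyde.

Step 12
Reactants: 15 methyl 6α,18-dihydroxy-13-oxo-12,13-secopodocarp-8(9)-en-12-oate
Product: 16 methyl 6α,18-dihydroxyhomodrim-8(9)-en-12-oate
Conditions: RhCl(PPh3)3 (1.1 equiv), toluene, 80 °C
Reagents that add atoms: none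
Why: Tsuji–Wilkinson decarbonylation (oxidative addition into the aldehyde C–H bond, CO extrusion, reductive elimination) removes C13 and turns C14 into the C8 methyl group.

Step 13
Reactants: 16 methyl 6α,18-dihydroxyhomodrim-8(9)-en-12-oate
Product: 17 methyl 6α,18-diacetoxyhomodrim-8(9)-en-12-oate
Conditions: Ac2O (4 equiv), pyridine, DMAP (cat.), CH2Cl2, 0 °C → rt
Reagents that add atoms: acetic anhydride, CC(=O)OC(C)=O
Why: DMAP-catalysed acylation esterifies the equatorial secondary 6α-OH and the neopentyl 18-OH while the C12 carboxyl is still masked as its methyl ester, giving acid-stable, non-participating protecting groups for the cationic step.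

Step 14
Reactants: 17 methyl 6α,18-diacetoxyhomodrim-8(9)-en-12-oate
Product: 19 6α,18-diacetoxyhomodrim-8(9)-en-12-oic acid, via lithium carboxylate 18 (not isolated)
Conditions: LiI (anhydrous, 5 equiv), pyridine, reflux; then cold 1 M HCl to pH 3
Reagents that add atoms: lithium iodide, [Li+].[I-] (lithium of 18)
Why: Nucleophilic O-alkyl cleavage of the methyl ester (SN2 ester dealkylation): iodide attacks the unhindered O-methyl carbon, the iodomethane formed is taken up by pyridine, and the two acetates survive because their O-alkyl carbons are secondary and neopentyl and no hydroxide or alkoxide is present, while the weak base leaves the tetrasubstituted β,γ-alkene in place.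

Step 15
Reactants: 19 6α,18-diacetoxyhomodrim-8(9)-en-12-oic acid
Product: 20 6α,18-diacetoxyhomodriman-12,8α-olide (trans-fused γ-lactone, 9α-H, 8β-CH3)
Conditions: FSO3H (5 equiv), 2-nitropropane, −78 °C, 20 min; Et3N at −78 °C, then aq. NaHCO3
Reagents that add atoms: none
Why: Fluorosulfonic acid protonates the tetrasubstituted C8=C9 alkene reversibly; axial protonation at C9 on the α face, anti to the axial C10 methyl group, gives the tertiary C8 cation with the CH2CO2H arm β-equatorial, and the carboxyl oxygen collapses onto C8 to form the C8–O bond (the alternative C9 cation cannot close a five-membered ring and reverts). The closest known reaction type is the superacid lactonisation of mono- and bicyclic homofarnesic acids to sclareolide-type 8α,12-lactones. The one ring closed is the γ-lactone O–C8–C9–C11–C12, formally a 5-endo addition across C8=C9 that is feasible because it runs stepwise through a free cation (cation–carboxyl collapse). C9 is controlled by the C10 methyl group (proton delivered trans to it), and C8 by equatorial α attack of the tethered oxygen, which avoids a developing 1,3-diaxial contact with that methyl group and gives the trans-fused lactone with the C8 methyl axial. The step needs kinetic control, because the cis-fused 8-epimer is the more stable lactone and strong acid can also trigger migration of the C10 methyl group; −78 °C, a short contact time and a cold amine quench are meant to secure this. The 6α- and 18-acetates are equatorial, cannot bridge to C8 and should not be cleaved at this temperature, so the carboxyl group is the only internal nucleophile.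

Step 16
Reactants: 20 6α,18-diacetoxyhomodriman-12,8α-olide
Product: 21 homodrimane-6α,8α,12,18-tetraol
Conditions: LiAlH4, THF, 0 → 50 °C
Reagents that add atoms: none
Why: Hydride reduction opens the lactone to the 8α,12-diol and cleaves both acetates in one operation without touching a stereocentre.

Step 17
Reactants: 21 homodrimane-6α,8α,12,18-tetraol
Product: 22 6α,8α,12,18-tetrakis(triethylsilyloxy)homodrimane
Conditions: TESOTf (6 equiv), 2,6-lutidine, CH2Cl2, −78 °C → rt
Reagents that add atoms: triethylsilyl triflate, CC[Si](CC)(CC)OS(=O)(=O)C(F)(F)F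
Why: Silylation with the triflate caps all four hydroxyls, including the tertiary 8α-OH, which must be blocked to prevent tetrahydrofuran formation when C12 is activated.

Step 18
Reactants: 22 6α,8α,12,18-tetrakis(triethylsilyloxy)homodrimane
Product: 23 6α,8α,18-tris(triethylsilyloxy)homodriman-12-ol
Conditions: PPTS (0.1 equiv), MeOH/CH2Cl2 (1:5), −20 → 0 °C, monitored
Reagents that add atoms: none
Why: Acid-catalysed methanolysis should remove the unhindered primary C12 silyl ether much faster than the neopentyl C18, secondary C6 and tertiary C8 silyl ethers (steric rate differences in silyl ether solvolysis).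

Step 19
Reactants: 23 6α,8α,18-tris(triethylsilyloxy)homodriman-12-ol
Product: 24 12-iodo-6α,8α,18-tris(triethylsilyloxy)homodrimane
Conditions: I2, PPh3, imidazole, CH2Cl2, 0 °C → rt
Reagents that add atoms: iodine, II
Why: Appel-type iodination (alkoxyphosphonium ion, SN2 by iodide) under imidazole buffering is tolerated by the silyl ethers.

Step 20
Reactants: 24 12-iodo-6α,8α,18-tris(triethylsilyloxy)homodrimane
Product: 25 12-ethynyl-6α,8α,18-tris(triethylsilyloxy)homodrimane (terminal C13≡C14 alkyne)
Conditions: LiC≡CH·H2NCH2CH2NH2, DMSO/THF, 0 °C → rt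
Reagents that add atoms: lithium acetylide–ethylenediamine complex, [Li]C#C.NCCN
Why: SN2 alkylation of the acetylide by the unbranched primary iodide installs C13 and C14.

Step 21
Reactants: 25 12-ethynyl-6α,8α,18-tris(triethylsilyloxy)homodrimane
Product: 27 (13E)-allylic alcohol (C12–C13(CH3)=C14H–C15H2OH on the tris-silylated decalin), via E-alkenyldimethylalane 26 (not isolated)
Conditions: Me3Al (3 equiv), Cp2ZrCl2 (0.5 equiv), CH2Cl2, 0 °C → rt; evaporate; n-BuLi, THF/hexane, −78 °C; (CH2O)n, −78 °C → rt
Reagents that add atoms: trimethylaluminium, C[Al](C)C; formaldehyde (from paraformaldehyde), C=O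
Why: Negishi zirconium-catalysed carboalumination adds methyl (to C13) and aluminium (to C14) syn across the alkyne, and the derived alanate attacks formaldehyde with retention, which fixes the E geometry of C13=C14 and adds C15.

Step 22
Reactants: 27 (13E)-allylic alcohol
Product: 28 (13E)-enal (C15 aldehyde)
Conditions: MnO2 (activated, excess), CH2Cl2, rt
Reagents that add atoms: none
Why: MnO2 oxidises only the allylic primary alcohol and leaves silyl ethers and alkene geometry untouched.

Step 23
Reactants: 29 4-methylfuran-2(5H)-one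
Product: 30 4-methyl-2-(trimethylsilyloxy)furan
Conditions: TMSOTf, Et3N, Et2O, 0 °C
Reagents that add atoms: trimethylsilyl triflate, C[Si](C)(C)OS(=O)(=O)C(F)(F)F
Why: Soft enolisation with O-silylation after γ-deprotonation gives the aromatic 2-silyloxyfuran, the dienolate equivalent of the butenolide.

Step 24
Reactants: 28 (13E)-enal; 30 4-methyl-2-(trimethylsilyloxy)furan
Product: 32 (15S,16S) 6,8,18-tris-O-triethylsilyl ether of the target, via 15-O-trimethylsilyl ether 31 (not isolated)
Conditions: Ti(OiPr)4 (20 mol %), (R)-BINOL (20 mol %), 30 (2 equiv), Et2O, −20 °C; aq. NaHCO3, then dilute citric acid/THF, 0 °C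
Reagents that add atoms: none
Why: Catalytic asymmetric vinylogous Mukaiyama aldol addition: the BINOL–titanium Lewis acid activates the enal for 1,2-attack by C5 of the silyloxyfuran to form C15–C16, the (R)-BINOL complex is expected to expose the Re face of the aldehyde (15S), and the open transition state of Lewis-acid-mediated silyloxyfuran additions should favour the syn (threo) relationship (16S), the remote decalin stereocentres having no influence.

Step 25
Reactants: 32 (15S,16S) 6,8,18-tris-O-triethylsilyl ether of the target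
Product: 33 CNP0255788.1, (5S)-5-[(1S,2E)-1-hydroxy-3-methyl-5-(6α,8α,18-trihydroxyhomodriman-11-yl-type decalin)pent-2-enyl]-4-methylfuran-2(5H)-one
Conditions: HF·pyridine, pyridine, THF, 0 °C → rt
Reagents that add atoms: none
Why: Fluoride-mediated cleavage of the three Si–O bonds under buffered, non-basic conditions should spare the butenolide (no C16 epimerisation) and the acid-sensitive allylic and tertiary alcohols.

**Compound list**

1 | dehydroabietic acid (abieta-8,11,13-trien-18-oic acid) | CC(C)c1ccc2c(c1)CC[C@@H]1[C@]2(C)CCC[C@@]1(C)C(=O)O | starting material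
2 | methyl dehydroabietate | CC(C)c1ccc2c(c1)CC[C@@H]1[C@]2(C)CCC[C@@]1(C)C(=O)OC | intermediate
3 | acetyl chloride | CC(Cl)=O | starting material
4 | methyl 12-acetylabieta-8,11,13-trien-18-oate | CC(C)c1c(C(C)=O)cc2c(c1)CC[C@@H]1[C@]2(C)CCC[C@@]1(C)C(=O)OC | intermediate
5 | methyl 12-acetoxyabieta-8,11,13-trien-18-oate | CC(C)c1c(OC(C)=O)cc2c(c1)CC[C@@H]1[C@]2(C)CCC[C@@]1(C)C(=O)OC | intermediate
6 | methyl 12-hydroxyabieta-8,11,13-trien-18-oate | CC(C)c1c(O)cc2c(c1)CC[C@@H]1[C@]2(C)CCC[C@@]1(C)C(=O)OC | intermediate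
7 | methyl 12-hydroxypodocarpa-8,11,13-trien-18-oate | Oc1cc2c(cc1)CC[C@@H]1[C@]2(C)CCC[C@@]1(C)C(=O)OC | intermediate
8 | methyl 12-methoxypodocarpa-8,11,13-trien-18-oate | COc1cc2c(cc1)CC[C@@H]1[C@]2(C)CCC[C@@]1(C)C(=O)OC | intermediate
9 | methyl 12-methoxypodocarpa-6,8,11,13-tetraen-18-oate | COc1cc2c(cc1)C=C[C@@H]1[C@]2(C)CCC[C@@]1(C)C(=O)OC | intermediate
10 | 12-methoxypodocarpa-6,8,11,13-tetraen-18-ol | COc1cc2c(cc1)C=C[C@@H]1[C@]2(C)CCC[C@@]1(C)CO | intermediate
11 | cyclic 6α-alkylborinate (B–H bridging C6α and O18) | COc1cc2c(cc1)C[C@H](B3)[C@@H]1[C@]2(C)CCC[C@@]1(C)CO3 | intermediate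
12 | 12-methoxypodocarpa-8,11,13-triene-6α,18-diol | COc1cc2c(cc1)C[C@H](O)[C@@H]1[C@]2(C)CCC[C@@]1(C)CO | intermediate
13 | 12-methoxypodocarpa-8(9),12-diene-6α,18-diol | COC1=CCC2=C(C1)[C@@]1(C)CCC[C@@](C)(CO)[C@@H]1[C@@H](O)C2 | intermediate
14 | methyl 13-hydroperoxy-6α,18-dihydroxy-13-methoxy-12,13-secopodocarp-8(9)-en-12-oate | COC(=O)CC1=C(CC(OC)OO)C[C@H](O)[C@H]2[C@](C)(CO)CCC[C@]12C | intermediate
15 | methyl 6α,18-dihydroxy-13-oxo-12,13-secopodocarp-8(9)-en-12-oate | COC(=O)CC1=C(CC=O)C[C@H](O)[C@H]2[C@](C)(CO)CCC[C@]12C | intermediate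
16 | methyl 6α,18-dihydroxyhomodrim-8(9)-en-12-oate | COC(=O)CC1=C(C)C[C@H](O)[C@H]2[C@](C)(CO)CCC[C@]12C | intermediate
17 | methyl 6α,18-diacetoxyhomodrim-8(9)-en-12-oate | COC(=O)CC1=C(C)C[C@H](OC(C)=O)[C@H]2[C@](C)(COC(C)=O)CCC[C@]12C | intermediate
18 | lithium 6α,18-diacetoxyhomodrim-8(9)-en-12-oate | [Li+].[O-]C(=O)CC1=C(C)C[C@H](OC(C)=O)[C@H]2[C@](C)(COC(C)=O)CCC[C@]12C | intermediate
19 | 6α,18-diacetoxyhomodrim-8(9)-en-12-oic acid | OC(=O)CC1=C(C)C[C@H](OC(C)=O)[C@H]2[C@](C)(COC(C)=O)CCC[C@]12C | intermediate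
20 | 6α,18-diacetoxyhomodriman-12,8α-olide | O=C1C[C@@H]2[C@@]3(C)CCC[C@@](C)(COC(C)=O)[C@@H]3[C@@H](OC(C)=O)C[C@@]2(C)O1 | intermediate
21 | homodrimane-6α,8α,12,18-tetraol | OCC[C@@H]1[C@@]2(C)CCC[C@@](C)(CO)[C@@H]2[C@@H](O)C[C@@]1(C)O | intermediate
22 | 6α,8α,12,18-tetrakis(triethylsilyloxy)homodrimane | CC[Si](CC)(CC)OCC[C@@H]1[C@@]2(C)CCC[C@@](C)(CO[Si](CC)(CC)CC)[C@@H]2[C@@H](O[Si](CC)(CC)CC)C[C@@]1(C)O[Si](CC)(CC)CC | intermediate
23 | 6α,8α,18-tris(triethylsilyloxy)homodriman-12-ol | OCC[C@@H]1[C@@]2(C)CCC[C@@](C)(CO[Si](CC)(CC)CC)[C@@H]2[C@@H](O[Si](CC)(CC)CC)C[C@@]1(C)O[Si](CC)(CC)CC | intermediate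
24 | 12-iodo-6α,8α,18-tris(triethylsilyloxy)homodrimane | ICC[C@@H]1[C@@]2(C)CCC[C@@](C)(CO[Si](CC)(CC)CC)[C@@H]2[C@@H](O[Si](CC)(CC)CC)C[C@@]1(C)O[Si](CC)(CC)CC | intermediate
25 | 12-ethynyl-6α,8α,18-tris(triethylsilyloxy)homodrimane | C#CCC[C@@H]1[C@@]2(C)CCC[C@@](C)(CO[Si](CC)(CC)CC)[C@@H]2[C@@H](O[Si](CC)(CC)CC)C[C@@]1(C)O[Si](CC)(CC)CC | intermediate
26 | E-alkenyldimethylalane (Al on C14, CH3 on C13) | C[Al](C)/C=C(\C)CC[C@@H]1[C@@]2(C)CCC[C@@](C)(CO[Si](CC)(CC)CC)[C@@H]2[C@@H](O[Si](CC)(CC)CC)C[C@@]1(C)O[Si](CC)(CC)CC | intermediate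
27 | (13E)-allylic alcohol (C15H2OH) | OC/C=C(\C)CC[C@@H]1[C@@]2(C)CCC[C@@](C)(CO[Si](CC)(CC)CC)[C@@H]2[C@@H](O[Si](CC)(CC)CC)C[C@@]1(C)O[Si](CC)(CC)CC | intermediate
28 | (13E)-enal (C15 aldehyde) | O=C/C=C(\C)CC[C@@H]1[C@@]2(C)CCC[C@@](C)(CO[Si](CC)(CC)CC)[C@@H]2[C@@H](O[Si](CC)(CC)CC)C[C@@]1(C)O[Si](CC)(CC)CC | intermediate
29 | 4-methylfuran-2(5H)-one | CC1=CC(=O)OC1 | starting material
30 | 4-methyl-2-(trimethylsilyloxy)furan | Cc1coc(O[Si](C)(C)C)c1 | intermediate
31 | 15-O-trimethylsilyl ether of 32 | CC1=CC(=O)O[C@@H]1[C@@H](O[Si](C)(C)C)/C=C(\C)CC[C@@H]1[C@@]2(C)CCC[C@@](C)(CO[Si](CC)(CC)CC)[C@@H]2[C@@H](O[Si](CC)(CC)CC)C[C@@]1(C)O[Si](CC)(CC)CC | intermediate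
32 | (15S,16S) 6,8,18-tris-O-triethylsilyl ether of the target | CC1=CC(=O)O[C@@H]1[C@@H](O)/C=C(\C)CC[C@@H]1[C@@]2(C)CCC[C@@](C)(CO[Si](CC)(CC)CC)[C@@H]2[C@@H](O[Si](CC)(CC)CC)C[C@@]1(C)O[Si](CC)(CC)CC | intermediate
33 | CNP0255788.1 | CC1=CC(=O)O[C@@H]1[C@@H](O)/C=C(\C)CC[C@@H]1[C@@]2(C)CCC[C@@](C)(CO)[C@@H]2[C@@H](O)C[C@@]1(C)O | target

**Step count and risks**

Total step count: 25. Longest linear sequence: 24 steps (steps 1–22, 24 and 25; step 23 prepares the furan partner).

Steps most likely to fail:

1. Step 15. Capture of the C8 cation on the β face, acid equilibration to the cis-fused lactone, or migration of the C10 methyl group would erode the C8/C9 outcome. Fallback: the C9–H and C8–O bonds are made by syn hydroboration instead. Setting out from 16, LiAlH4 (THF, 0 °C → rt) gives homodrim-8(9)-ene-6α,12,18-triol F1. Excess BH3·THF (0 → 50 °C) followed by NaOH/H2O2 is expected to add hydrogen to C9 and boron to C8 (the carbon remote from the quaternary C10) from the α face, anti to the C10 methyl group. Oxidation with retention gives tetraol 21, where the route is rejoined.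

2. Step 24. Insufficient facial or syn/anti control in the aldol addition, or competing conjugate addition, would give inseparable side-chain diastereomers. Fallback: auxiliary-controlled construction of C15/C16 followed by butenolide annulation, setting out from 28 and returning at 33. (R)-4-Benzyl-3-[(4-methoxybenzyloxy)acetyl]oxazolidin-2-one F2 is made from (R)-4-benzyloxazolidin-2-one, n-BuLi and (4-methoxybenzyloxy)acetyl chloride. Its boron enolate (Bu2BOTf, Et3N, CH2Cl2, −78 → 0 °C) adds to 28 in an Evans syn-aldol reaction to give the syn-aldol imide adduct F3, with the C15 and C16 configurations of the target. Me3Al/MeNHOMe·HCl converts it into the N-methoxy-N-methylamide F4, and TESOTf/2,6-lutidine gives the 15-O-triethylsilyl N-methoxy-N-methylamide F5. MeMgBr gives the C17 methyl ketone F6, and DDQ (CH2Cl2/pH 7 buffer) removes the 4-methoxybenzyl group to give the 16-hydroxy C17 methyl ketone F7. Ph3P=C=C=O (toluene, 80 °C; O-acylation to the ester ylide, then intramolecular Wittig reaction on the C17 ketone) gives the 6,8,15,18-tetrakis-O-triethylsilyl ether of the target F8, which HF·pyridine converts into 33.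

3. Step 11. Competing ozonation of the C8=C9 alkene, or isomerisation of the β,γ-unsaturated aldehyde into conjugation, would destroy the ring C cleavage. Fallback without ozone, setting out from 13: OsO4 (cat.)/NMO dihydroxylates only the enol ether (Upjohn conditions; the hindered tetrasubstituted alkene is far slower) and, after loss of methanol, gives 13-hydroxy-12-oxopodocarp-8(9)-ene-6α,18-diol F9. Pb(OAc)4 in MeOH/benzene cleaves the α-hydroxy ketone to the C12 methyl ester and C13 aldehyde, that is 15, where the route is rejoined.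

**Further compounds**

F1 | step 15 | homodrim-8(9)-ene-6α,12,18-triol | OCCC1=C(C)C[C@H](O)[C@H]2[C@](C)(CO)CCC[C@]12C
F2 | step 24 | (R)-4-benzyl-3-[(4-methoxybenzyloxy)acetyl]oxazolidin-2-one | O=C1OC[C@@H](Cc2ccccc2)N1C(=O)COCc1ccc(OC)cc1
F3 | step 24 | syn-aldol imide adduct (15-OH, 16-O-PMB) | O=C1OC[C@@H](Cc2ccccc2)N1C(=O)[C@H](OCc1ccc(OC)cc1)[C@@H](O)/C=C(\C)CC[C@@H]1[C@@]2(C)CCC[C@@](C)(CO[Si](CC)(CC)CC)[C@@H]2[C@@H](O[Si](CC)(CC)CC)C[C@@]1(C)O[Si](CC)(CC)CC
F4 | step 24 | N-methoxy-N-methylamide (15-OH, 16-O-PMB) | CON(C)C(=O)[C@H](OCc1ccc(OC)cc1)[C@@H](O)/C=C(\C)CC[C@@H]1[C@@]2(C)CCC[C@@](C)(CO[Si](CC)(CC)CC)[C@@H]2[C@@H](O[Si](CC)(CC)CC)C[C@@]1(C)O[Si](CC)(CC)CC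
F5 | step 24 | 15-O-triethylsilyl N-methoxy-N-methylamide | CON(C)C(=O)[C@H](OCc1ccc(OC)cc1)[C@@H](O[Si](CC)(CC)CC)/C=C(\C)CC[C@@H]1[C@@]2(C)CCC[C@@](C)(CO[Si](CC)(CC)CC)[C@@H]2[C@@H](O[Si](CC)(CC)CC)C[C@@]1(C)O[Si](CC)(CC)CC
F6 | step 24 | C17 methyl ketone (16-O-PMB, 15-O-TES) | CC(=O)[C@H](OCc1ccc(OC)cc1)[C@@H](O[Si](CC)(CC)CC)/C=C(\C)CC[C@@H]1[C@@]2(C)CCC[C@@](C)(CO[Si](CC)(CC)CC)[C@@H]2[C@@H](O[Si](CC)(CC)CC)C[C@@]1(C)O[Si](CC)(CC)CC
F7 | step 24 | 16-hydroxy C17 methyl ketone (15-O-TES) | CC(=O)[C@H](O)[C@@H](O[Si](CC)(CC)CC)/C=C(\C)CC[C@@H]1[C@@]2(C)CCC[C@@](C)(CO[Si](CC)(CC)CC)[C@@H]2[C@@H](O[Si](CC)(CC)CC)C[C@@]1(C)O[Si](CC)(CC)CC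
F8 | step 24 | 6,8,15,18-tetrakis-O-triethylsilyl ether of the target | CC1=CC(=O)O[C@@H]1[C@@H](O[Si](CC)(CC)CC)/C=C(\C)CC[C@@H]1[C@@]2(C)CCC[C@@](C)(CO[Si](CC)(CC)CC)[C@@H]2[C@@H](O[Si](CC)(CC)CC)C[C@@]1(C)O[Si](CC)(CC)CC
F9 | step 11 | 13-hydroxy-12-oxopodocarp-8(9)-ene-6α,18-diol | O=C1C(O)CC2=C(C1)[C@@]1(C)CCC[C@@](C)(CO)[C@@H]1[C@@H](O)C2
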